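4 questions stand on this flask, and I answer them through one dimensionless number.

| flask | D | E | remark | time |
|---|---|---|---|---|
| oak | 5 mM (fed, over 1.5 s) | 1 mM | the very flask that is asked about, followed so far |  |
| alder | 5 mM (fed, over 1.5 s) | 0.67 mM | run made earlier |  |
| flask | 5.0 mM (fed, over 1.5 s) | 1.00 mM |  | 6.0 min |

| run | time / min | D / % | Q / % | X / % |
|---|---|---|---|---|
| oak | 0.500 | 9.9 | 24.4 | 23.8 |
| oak | 1.00 | 9.4 | 23.3 | 27.0 |
| oak | 1.33 | 9.6 | 23.0 | 27.5 |
| oak | 2.00 | 9.0 | 23.1 | 27.5 |
| oak | 2.50 | 8.7 | 22.9 | 28.0 |
| alder | 0.200 | 13.9 | 30.7 | 15.0 |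
| alder | 0.333 | 11.3 | 28.5 | 21.5 |
| alder | 0.667 | 10.9 | 25.9 | 27.2 |
| alder | 1.33 | 10.1 | 25.3 | 29.9 |
| alder | 2.50 | 10.7 | 25.5 | 30.3 |

(readings scatter by 0.3 percentage points)

- why nothing more happens at 6.0 min, or that something still does (it is still moving / all of D has reacted / forward and back rates have come level)
- conversion of D at 6.0 min
- amount of Q at 6.0 min, in percent of the D charged
- amount of X at 6.0 min, in percent of the D charged

- the numbers in the tables scatter by 0.3 percentage points (one standard deviation)
- the reaction counts as stopped when no species that holds the D changes by six tenths of a point or more over the second half of the time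

1. E is the limiting reagent, since 1.00 mM is less than the 5.0 mM of D. I define f as one minus E charged over D charged, the free share of D. It is 0.800 for this flask, and the alder run has 0.866.
2. The sum of D, Q and X reads 59.6% in the oak run at 2.50 min and 66.5% in the alder run at 2.50 min. The ratio of these sums is 0.896 and the ratio of the free shares is 0.924, so I take E to remove D one for one.
3. To test f, I scale the last alder readings by the ratio of free shares. X becomes 28.0% against 28.0% read in the oak run, Q 23.6% against 22.9%, and D 9.88% against 8.7%. X agrees, while Q stands off by 0.66 percentage points and D by 1.2 points. Each of these gaps sets one reading against one reading, and D in the alder run itself reads 10.1% and then 10.7% at its last two times, so I put the gaps down to scatter and let one number stand for the plateau.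
4. D remains while the oak readings stay nearly flat, so I expect rates level at 6.0 min, with conversion 90.1%, Q 23.6% and X 28.0%.
5. The forecast says “the flask should sit at its plateau”: forward and back rates have come level, conversion 91.1%, Q 22.9%, X 28.1%. Its Q is lower than mine.

The result:

    D ⇌ Q (K = 2.50, k = 0.340 s⁻¹)
    D ⇌ J (K = 2.20, k = 0.0300 s⁻¹)
    D + E → G (k = 1700 M⁻¹ s⁻¹)
    Q ⇌ J (k = 0.260 s⁻¹)
    Q ⇌ X (K = 1.20, k = 0.0570 s⁻¹)

The flask gives forward and back rates have come level, conversion 90.8%, Q 23.0% and X 27.6%, so the forecast stands; it would fail on Q at about 1.87 mM of E, where Q has moved by 5 points. At 6.00 min this flask holds G at 20.0% of the D charged and E at 0%. With 20 mM of D, f is 0.950, and the Q per free share of this flask scales to 27.3%; that neighbour gives 27.3%.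

All runs are calculated with made-up constants, noise included.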